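Early on, a flask of substrate makes target first and products later, and the set-ups below differ in how long that target stands.

the same everywhere: substrate 40 mM
- green: a single well-mixed tank run continuously and read at steady state, 9.00 min in it on average
- amber: a closed flask charged with all of it at once and left for 3.0 min; time 3.0 min
- blue: one stirred flow tank at steady state, fed with the mixture as stated, mean residence time 3.0 min
    substrate ⇌ target (K1 = 0.86, k1 = 0.0042 s⁻¹)
    target ⇌ isomer of the product A (K2 = 6.3, k2 = 0.0041 s⁻¹)
    target ⇌ isomer of the product B (K3 = 2.5, k3 = 7.4 × 10⁻⁴ s⁻¹)
    target → over-reaction product (k4 = 7.4 × 10⁻⁴ s⁻¹)
- order of the set-ups by the share of target in all that became target or isomer of the product A or isomer of the product B or over-reaction product, at the outlet or at the end, highest first (green / amber / blue)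
- share of target in all that became target or isomer of the product A or isomer of the product B or over-reaction product, at the outlet or at the end, green
- share of target in all that became target or isomer of the product A or isomer of the product B or over-reaction product, at the outlet or at the end, amber
- share of target in all that became target or isomer of the product A or isomer of the product B or over-reaction product, at the outlet or at the end, blue
- the stated concentrations are those of everything mixed, before any reaction; amounts are the same in each set-up
- run time (amber): 3.0 min

1. Here is the puzzle. Substrate gives target with a forward half-life of 2.8 min, the way to isomer of the product A alone removes target with a forward half-life of 2.82 min, and amber runs 3.0 min, longer than either. Adding the three forward constants out of target gives 0.335 min⁻¹, more than the 0.252 min⁻¹ that makes it, yet I expect amber to keep over half of its converted fraction as target.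

2. The puzzle clears once I keep a constant apart from a rate: loss is the constant times the fraction of target, and that fraction starts at nothing. I call D the drain constant, and, back reactions aside, products per target equal D times the mean time target has stood, its age, so the share is one over one plus that product.

3. In a tank the age is the residence time. Each reversible way counts as its constant times that time, divided by one plus this product over its equilibrium constant. Products per target are then 0.920 in blue and 2.38 in green, which gives shares of 52.1 % and 29.6 %.

4. In amber, target rises from nothing, so I estimate its age as somewhere between half the run and the whole run, which, back reactions aside, puts the share between 49.9 % and 66.6 %. I commit to the middle, 58.2 %, which puts amber first, then blue, then green.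

The forecast says amber > blue > green, with 29.6 %, 58.3 % and 52.1 % for green, amber and blue, remarking “The substrate cancels out”. The simulation gives amber > blue > green, with 29.6 % for green, 58.3 % for amber and 52.1 % for blue.

In amber, with each step taken net, target is made 2.66 times as fast as it is used at 1.06 min and 1.03 times as fast at 3.00 min, and the products per target at the end of amber, divided by D with back reactions aside, put its age at 2.13 min, longer than half the run. In the neighbouring flask, amber read at 50 s, D times half that time gives a share of 87.8 %, and that flask stands at 86.5 %.

All constants come from no measurement; the run is a simulation.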